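The runs stem from a simulated flask for an exercise; scatter was added.

Which flask should I charge for D, the thin one left long or the strong one read early?

- the winner by amount of D, in percent of the G charged; "neither" if no more than 2 percentage points parts them (Thursday's / Sunday's / neither)
- how much D is there at the end, in percent of the G charged: Thursday's
- how much D is there at the end, in percent of the G charged: Sunday's

| flask | G | remark | time |
|---|---|---|---|
| north-east | 0.34 M | run made earlier |  |
| Thursday's | 0.10 M |  | 100 min |
| Sunday's | 0.31 M |  | 25 min |

north-east run (percent of the G charged)

| time / min | D / % | G / % |
|---|---|---|
| 0.667 | 45 | 49 |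
| 1.33 | 43 | 42 |
| 2.00 | 42 | 39 |
| 3.00 | 41 | 35 |
| 5.00 | 37 | 25 |
| 8.00 | 30 | 17 |

(standard deviation of a reading: 1.5 percentage points)



The decision hung on the first reading of the north-east run, where D stood at 45% and G at 49% after 0.667 min. I read that as a fast reversible split of G into D and an unseen partner, one of each. With d and g as the fractions of the charge in D and G, twice the charge times d times d over g gives 0.281 M. This is the balance charge, the charge at which such a split leaves G and D equal, the symmetric case against which I held each charge, and as a figure from one reading it carries that reading's scatter.

Thursday's charge lies below it and Sunday's above it. Before any loss, D should therefore be 67.5% of G plus D in Thursday's flask, more than the 48.4% in Sunday's.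

But G plus D had fallen to 47.0% by 8.00 min in the north-east run, and I had readings at one charge, so I had none of how this drain moves with charge. My own reckoning stopped at those two shares: I would charge Thursday's if dilution slowed the drain, and not otherwise.

The forecast chose Sunday's, with 0.7% (0% to 3%) for Thursday's and 12% (5% to 17%) for Sunday's: “the long time leaves under 1%”.

Thursday's ended at 25.9% of D and Sunday's at 20.4%, so Thursday's won.

    G ⇌ D + J (K = 0.136 M, k = 0.0885 /s)
    G + D → E (k = 0.00808 /M/s)
    G + J → X (k = 0.0110 /M/s)

The main reason for the low D in Thursday's flask was the backward run from D + J to G: without that run Thursday's held 98.5% of D instead of 25.9%. With J in place of the assumed partner, G over D should equal twice J over the balance charge. At Thursday's J of 0.0204 M that gives 0.145, and the flask stood at 0.150. At Sunday's J of 0.0476 M it gives 0.339, and that flask stood at 0.349.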